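## Structural features

Sophoraflavanone A is a flavanone. Ring A is a benzene ring with hydroxyls at C5 and C7, fused through C4a–C8a to ring C, a dihydropyran-4-one (O1, C2, C3, C4=O). Ring B, a 4-hydroxyphenyl group, sits on C2. C2 is the only stereocentre and is S. It has no stereogenic neighbour, but it is a benzylic ether carbon β to the C4 ketone: enolisation at C3 and β-elimination of the phenolic O1 (reversible opening to the 2'-hydroxychalcone) racemise it in base and, more slowly, in hot acid. A geranyl chain ((2E)-3,7-dimethylocta-2,6-dien-1-yl) is attached to C8, between C8a and the C7 hydroxyl. The fragile elements are C2, the two trisubstituted alkenes (which cyclise onto the C7 hydroxyl under strong acid and exclude hydrogenolysis) and the electron-rich ring A. The real difficulty is double: electrophilic geranylation of a phloroglucinol-type ring does not distinguish C8 from C6, and most late closures of ring C set C2 under conditions that can also erase it. The key step uses the fact that ring A is a 1,3-dioxygenated benzene joined to ring C only at C4a–C8a. Carbons C5–C8, with both oxygens and the geranyl group, can therefore come from one acyclic diene that adds across the C4a=C8a alkene of a ring C already holding C2 in the S configuration.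

## Logic of the disconnections

**16 from 15.** The O–acyl bond of the ring B ester is cut. Ring B must be masked through nitration and cycloaddition, and an ester is preferred to an acetal ether for three reasons. It keeps ring B at about benzene reactivity toward the nitrating agent. It disfavours ionisation of the benzylic C2–O1 bond in 5, whose O1 is the leaving group of a vinylogous nitro acid. It comes off without mineral acid. The gain is that the sequence starts from 1 with no protection step. The demand is a near-neutral ester cleavage that neither opens ring C nor touches the alkenes.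

**15 from 5 and 12.** C4a–C5 and C8–C8a are cut, after formally returning HNO2 across C4a–C8a and CH3OH to C5 and silylating both phenols. This removes ring A, both its oxygens and the geranyl group in one operation and reduces the target to a monocyclic chiral enone and an acyclic diene. The geranyl group is at C8 by construction. The forward step demands a regioselective [4+2] addition, then aromatisation without base, because 5 and 15 both lose C2 integrity by β-elimination of O1.

**5 from 4.** The C–N bond at the α-carbon of the enone is cut. The nitro group is the activator, the regiochemical director and a traceless leaving group, and its removal leaves a simple vinylogous ester. The demand is a nitration that attacks only the enol-ether carbon and needs no base in reaction or work-up.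

**4 from 1 and 2.** C2–C3 and O1–C6 of the pyranone are cut (a hetero-Diels–Alder retron). Ring C falls apart into an aromatic aldehyde and a four-carbon silyloxy diene, both commercial. The demand is catalyst control of the aldehyde face, since this step sets the only stereocentre of the synthesis.

**12 from 10 and then 9.** The two O–Si bonds are cut, which returns the diene to a β-keto ester. The demand is deprotonation at the γ-carbon and a C3=C4 geometry with the chain pointing outward, so that the s-cis conformation is accessible.

**9 from 6 and 7.** The C4–C5 bond between the γ-carbon of the keto ester and the allylic carbon of the chain is cut, giving two commercial materials. The demand is alkylation at the terminal carbon of the dianion only, with SN2 regiochemistry and retention of the E alkene.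

## Other disconnections considered

**Alternative 1:** The cut is at O1–C8a and C4–C4a, separating ring A as an aryne from a chiral three-carbon acid that carries ring B.

- Forward step: CsF would unmask the C4a–C8a aryne from 2-geranyl-3,5-bis(methoxymethoxy)-6-(trimethylsilyl)phenyl trifluoromethanesulfonate A3 in the presence of (3R)-3-(tert-butyldimethylsilyloxy)-3-[4-(methoxymethoxy)phenyl]propanoic acid A2. The carboxylate oxygen should add to C8a, the aryne carbon remote from the C5 oxygen, and the C4a anion should attack the acyl carbon. This would give (3R)-3-(tert-butyldimethylsilyloxy)-1-[3-geranyl-2-hydroxy-4,6-bis(methoxymethoxy)phenyl]-3-[4-(methoxymethoxy)phenyl]propan-1-one A1. Desilylation, Mitsunobu closure of O1–C2 with inversion (3R to 2S) and cleavage of three acetals would finish the synthesis.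
- In its favour: insertion of arynes into the C–O bond of carboxylic acids is an established reaction type, so on precedent for the key step this alternative is better than the chosen plan. It also fixes the geranyl group at C8 by construction, so the two plans are equal on regiochemical logic. It is convergent.
- Against it here: the regiochemical burden moves to A3, a benzene with five different substituents whose preparation would take more steps than the whole chosen route. Both aryne carbons are flanked by substituents, so proton transfer to the aryl anion (aryl ester, no C–C bond) can compete. The β-silyloxy acid A2 and ketone A1 meet hot fluoride and can eliminate to the cinnamate or chalcone, which erases the stereocentre. The Mitsunobu displacement is at a 4-alkoxybenzylic carbinol, where ionisation can erode the inversion. Three acetals must be removed with acid beside the geranyl group.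
- Comparison: the chosen plan sets C2 once, catalytically, and never breaks a bond to it, whereas here the stereocentre is inverted late. In step count the alternative is clearly longer.

**Alternative 2:** The cut takes C4 out as a carbonyl carbon (C4a–C4 and C4–C3) and opens O1–C2. This leaves 2-geranyl-6-iodo-3,5-bis(methoxymethoxy)phenol A5, carbon monoxide A7 and 1-ethynyl-4-(methoxymethoxy)benzene A6.

- Forward step: zerovalent palladium formed from PdCl2(PPh3)2 would insert into the C–I bond of A5, take up A7 and couple with A6 to an alkynone. A secondary amine would close this 6-endo through the phenol to 8-geranyl-5,7-bis(methoxymethoxy)-2-[4-(methoxymethoxy)phenyl]chromen-4-one A4.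
- In its favour: three simple components are joined and ring C is closed in one operation, and the reaction type is well established. In convergence and in precedent for the key step the alternative is better than the chosen plan. The geranyl position is again fixed by the substrate, so the plans are equal on that point once A5 is in hand.
- Against it here: A4 is a flavone, so C2 is planar and the only stereocentre is not addressed. It would have to be created afterwards by an enantioselective 1,4-reduction of a β-aryl-β-aryloxy enone (for example copper hydride from Cu(OAc)2, a chiral bisphosphine and a silane). That reduction must spare two trisubstituted alkenes, stop at the ketone and not open ring C, which is less secure than any step of the chosen route. The iodine of A5 lies between two oxygen substituents and its phenol between iodine and geranyl, so oxidative addition and cyclisation are hindered and 5-exo closure to an aurone competes. The regioselective preparation of A5 brings back the C6/C8 question.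
- Comparison: the alternative builds ring C last on a finished ring A, and the chosen plan does the reverse on an already chiral ring C. Mechanistically it trades one unprecedented cycloaddition for an unsolved asymmetric reduction. It is not shorter, since A5 needs several steps, the reduction adds one and three acetals must then be cleaved with acid.

**Alternative 3:** The cut is C2–C3. The precursor is 2-diazo-1-[4,6-bis(tert-butyldimethylsilyloxy)-2-{[4-(tert-butyldimethylsilyloxy)phenyl]methoxy}-3-geranylphenyl]ethan-1-one A9, in which ring B is still a benzyl ether on the future O1.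

- Forward step: a chiral tetracarboxylate of divalent rhodium such as Rh2(PTTL)4 (dirhodium tetrakis[N-phthaloyl-tert-leucinate], the enantiomer that delivers the 2S configuration) would release N2. The carbene at C3 would insert into one of the two enantiotopic benzylic C–H bonds, closing ring C by 1,6-insertion and setting C2. The product would be (2S)-5,7-bis(tert-butyldimethylsilyloxy)-2-[4-(tert-butyldimethylsilyloxy)phenyl]-8-geranylchroman-4-one A8, and fluoride would then remove three silyl ethers in one step.
- In its favour: ring C and the stereocentre are made together at the final oxidation level, and the C–H bond is activated by the ether oxygen and by the electron-rich aryl group. The all-silyl end game is as mild as the ester cleavage of the chosen plan, so the plans are equal there. C–H insertion of diazoketones next to an ether oxygen to give chromanones is a known reaction type, so precedent is somewhat better than for step 6.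
- Against it here: the ether oxygen can attack the carbene to give a five-membered oxonium ylide, whose 1,2-benzyl shift leads to a benzofuranone. The carbene can also cyclopropanate the geranyl alkenes or add to ring B. Acceptor-only carbenes are less predictable in enantioselectivity than the aldehyde cycloaddition of step 1. A9 requires selective benzylation of the hydroxyl flanked by geranyl and acyl, which is the C6/C8 problem in another form, and it needs a diazo-forming step.
- Comparison: structurally the plans are complementary. Here the stereocentre depends on catalyst control in a step with several competing carbene pathways, whereas the chosen plan sets it in a dependable first step and then only has to preserve it. The differentiation of the ring A oxygens makes the alternative longer.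

Key step: step 6

Assumption on the chemistry: the titanium complex of (S)-1,1'-bi-2-naphthol is taken to direct the diene to the Si face of the aldehyde carbon, which gives 2S. If the sense is the opposite, the (R)-ligand is used and nothing else changes.

Remark on the chemistry: the geometry at C2=C3 of 10 and at C1=C2 of 12 is left undefined, because these carbons become aromatic carbons of ring A.

## Route

Step 1
Reactants: 1 4-formylphenyl acetate; 2 (E)-1-methoxy-3-(trimethylsilyloxy)buta-1,3-diene
Product: 4 4-[(2S)-4-oxo-3,4-dihydro-2H-pyran-2-yl]phenyl acetate, via silylated aldol adduct 3 (not isolated)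
Conditions: (S)-1,1'-bi-2-naphthol ((S)-BINOL, 20 mol %), Ti(OiPr)4 (10 mol %), 4 Å MS, Et2O, −20 °C; then CF3CO2H, CH2Cl2, 0 °C
Reagents that add atoms: none
Why: Catalytic enantioselective hetero-Diels–Alder reaction in its stepwise Mukaiyama aldol form: the titanium binaphtholate binds the aldehyde, the diene terminus adds to the Si face to give 3 after silyl transfer, and acid closes ring C by conjugate addition of the oxygen and loss of methanol. The acyloxy-substituted aldehyde is a good electrophile, and the low temperature should keep the aryl ester from exchanging with isopropoxide.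

Step 2
Reactants: 4 4-[(2S)-4-oxo-3,4-dihydro-2H-pyran-2-yl]phenyl acetate
Product: 5 4-[(2S)-5-nitro-4-oxo-3,4-dihydro-2H-pyran-2-yl]phenyl acetate
Conditions: Bu4NNO3 (1.1 equiv), (CF3CO)2O (1.1 equiv), CH2Cl2, −20 → 0 °C; cold pH 7 buffer wash, short silica plug, used at once
Reagents that add atoms: tetrabutylammonium nitrate, CCCC[N+](CCCC)(CCCC)CCCC.[O-][N+](=O)[O-]
Why: Electrophilic nitration of a push–pull alkene by trifluoroacetyl nitrate formed in the flask, the reaction type used for cyclic enol ethers and chromone-type vinylogous esters; C5 is the only nucleophilic carbon, and the C5–H of the resulting α-nitro oxocarbenium ion is lost at once, so no amine base is needed. The ester keeps ring B far less reactive than an alkoxyarene and holds back ionisation of C2–O1; base is avoided because enolisation at C3 would expel O1 as a vinylogous nitro-acid anion.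

Step 3
Reactants: 6 methyl acetoacetate; 7 geranyl bromide ((2E)-1-bromo-3,7-dimethylocta-2,6-diene)
Product: 9 methyl (6E)-7,11-dimethyl-3-oxododeca-6,10-dienoate, via acetoacetate dianion 8 (not isolated)
Conditions: NaH, THF, 0 °C; n-BuLi, 0 °C; 7 (1.0 equiv), 0 °C → rt; aq. NH4Cl
Reagents that add atoms: none
Why: γ-Alkylation of a β-keto ester dianion: the more basic terminal carbanion of 8 reacts with the primary allylic bromide by SN2, which keeps the E alkene, and one equivalent of bromide limits dialkylation.

Step 4
Reactants: 9 methyl (6E)-7,11-dimethyl-3-oxododeca-6,10-dienoate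
Product: 10 methyl (6E)-7,11-dimethyl-3-(trimethylsilyloxy)dodeca-2,6,10-trienoate
Conditions: Me3SiCl, Et3N, hexane, rt; filtration, concentration
Reagents that add atoms: chlorotrimethylsilane, C[Si](C)(C)Cl
Why: O-Silylation of the enol of a β-keto ester under soft enolisation; either C2=C3 isomer gives the same dienolate in the next step.

Step 5
Reactants: 10 methyl (6E)-7,11-dimethyl-3-(trimethylsilyloxy)dodeca-2,6,10-trienoate
Product: 12 (3Z,6E)-1-methoxy-7,11-dimethyl-1,3-bis(trimethylsilyloxy)dodeca-1,3,6,10-tetraene, via lithium dienolate 11 (not isolated)
Conditions: LiN(iPr)2, THF, −78 °C; Me3SiCl, −78 → 0 °C; hexane, filtration under argon, concentration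
Reagents that add atoms: chlorotrimethylsilane, C[Si](C)(C)Cl
Why: Kinetic γ-deprotonation of the β-silyloxy enoate gives the extended dienolate 11, which the hard silicon electrophile traps on oxygen as the ketene acetal. The chain should prefer the position away from C2 (3Z), the isomer that can reach the s-cis conformation; the non-aqueous work-up protects the hydrolytically labile product.

Step 6
Reactants: 5 4-[(2S)-5-nitro-4-oxo-3,4-dihydro-2H-pyran-2-yl]phenyl acetate; 12 (3Z,6E)-1-methoxy-7,11-dimethyl-1,3-bis(trimethylsilyloxy)dodeca-1,3,6,10-tetraene
Product: 15 4-[(2S)-8-geranyl-5,7-dihydroxy-4-oxo-3,4-dihydro-2H-chromen-2-yl]phenyl acetate, via nitro cycloadduct 13 (not isolated), via bis(trimethylsilyl) ether 14 (not isolated)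
Conditions: 12 (1.5 equiv), NaHCO3 (dry powder, 3 equiv), toluene, −20 °C → rt, then 80 °C; filtration; aq. citric acid, THF, 0 °C → rt
Reagents that add atoms: none
Why: Proposed new method: the electron-rich diene 12 and the push–pull nitroalkene of 5 are matched for a strongly asynchronous normal-demand Diels–Alder reaction in which the geranyl-bearing terminus C4 of 12 bonds to the enol-ether carbon of 5 (future C8a, β to both C=O and NO2) and the ketene-acetal carbon C1 bonds to the nitro-bearing carbon (future C4a), giving the cis-fused adduct 13; the closest known reaction type is the Diels–Alder and aromatisation sequence of 3-nitrochromones, sulfinyl enones and haloquinones with 1-alkoxy-1,3-bis(silyloxy) dienes. Ring A is closed by an intermolecular [4+2] annulation, and if the process is stepwise the second bond forms by 6-exo-trig attack of the nitronate carbon on the silyloxy(methoxy)carbenium carbon. On warming, 13 should lose HNO2 by thermal syn-elimination (H at C8a and NO2 at C4a are cis) and methanol by 1,4-elimination across C5 and C8, which aromatises ring A to 14, and mild aqueous acid then frees the two phenols. No new stereocentre survives, since the centres formed at C4a, C5, C8 and C8a are all erased on aromatisation, so facial selectivity is irrelevant and C2 is never part of the reacting array. The step needs regioselectivity (C8 to C8a and not to C4a), which the polarisation of both partners secures. It needs periselectivity for the carbocyclic [4+2] over cycloaddition through the nitro or carbonyl oxygen, which the nucleophilic carbon terminus of the diene and the irreversible aromatisation should favour. It also needs ring C and the C2–O1 bond to stay intact: no amine base is present to enolise C3 or to trigger β-elimination of O1, solid NaHCO3 only takes up the HNO2 set free (and is filtered off before the acid step to avoid nitrosation of the new arene), and the acetoxy group on ring B disfavours ionisation at the benzylic carbon.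

Step 7
Reactants: 15 4-[(2S)-8-geranyl-5,7-dihydroxy-4-oxo-3,4-dihydro-2H-chromen-2-yl]phenyl acetate
Product: 16 sophoraflavanone A, (2S)-8-[(2E)-3,7-dimethylocta-2,6-dien-1-yl]-5,7-dihydroxy-2-(4-hydroxyphenyl)-2,3-dihydro-4H-chromen-4-one
Conditions: NH4OAc (8 equiv), MeOH–H2O (4:1), rt
Reagents that add atoms: none
Why: Solvolysis of an aryl acetate under essentially neutral conditions (transesterification to methyl acetate); the aryl ester is by far the most labile group present. The medium is not basic enough to enolise C3 and open ring C to the chalcone, and no acid is present to cyclise the geranyl alkenes onto the C7 hydroxyl.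

## Compound list

1 | 4-formylphenyl acetate (4-acetoxybenzaldehyde) | CC(=O)Oc1ccc(C=O)cc1 | starting material
2 | (E)-1-methoxy-3-(trimethylsilyloxy)buta-1,3-diene | CO/C=C/C(=C)O[Si](C)(C)C | starting material
3 | 4-[(1S,4E)-5-methoxy-3-oxo-1-(trimethylsilyloxy)pent-4-en-1-yl]phenyl acetate (not isolated) | CO/C=C/C(=O)C[C@H](O[Si](C)(C)C)c1ccc(OC(C)=O)cc1 | intermediate
4 | 4-[(2S)-4-oxo-3,4-dihydro-2H-pyran-2-yl]phenyl acetate | O=C1C=CO[C@H](c2ccc(OC(C)=O)cc2)C1 | intermediate
5 | 4-[(2S)-5-nitro-4-oxo-3,4-dihydro-2H-pyran-2-yl]phenyl acetate | O=[N+]([O-])C1=CO[C@H](c2ccc(OC(C)=O)cc2)CC1=O | intermediate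
6 | methyl acetoacetate | COC(=O)CC(C)=O | starting material
7 | geranyl bromide, (2E)-1-bromo-3,7-dimethylocta-2,6-diene | CC(C)=CCC/C(C)=C/CBr | starting material
8 | sodium lithium 1-methoxybuta-1,3-diene-1,3-bis(olate), the dianion of 6 (not isolated) | [Na+].[Li+].COC([O-])=CC([O-])=C | intermediate
9 | methyl (6E)-7,11-dimethyl-3-oxododeca-6,10-dienoate | COC(=O)CC(=O)CC/C=C(\C)CCC=C(C)C | intermediate
10 | methyl (6E)-7,11-dimethyl-3-(trimethylsilyloxy)dodeca-2,6,10-trienoate (C2=C3 geometry undefined) | COC(=O)C=C(O[Si](C)(C)C)CC/C=C(\C)CCC=C(C)C | intermediate
11 | lithium (3Z,6E)-1-methoxy-7,11-dimethyl-3-(trimethylsilyloxy)dodeca-1,3,6,10-tetraen-1-olate (not isolated) | [Li+].COC([O-])=C/C(O[Si](C)(C)C)=C/C/C=C(\C)CCC=C(C)C | intermediate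
12 | (3Z,6E)-1-methoxy-7,11-dimethyl-1,3-bis(trimethylsilyloxy)dodeca-1,3,6,10-tetraene (C1=C2 geometry undefined) | COC(O[Si](C)(C)C)=C/C(O[Si](C)(C)C)=C/C/C=C(\C)CCC=C(C)C | intermediate
13 | 4-[(2S)-8-geranyl-5-methoxy-4a-nitro-4-oxo-5,7-bis(trimethylsilyloxy)-3,4,4a,5,8,8a-hexahydro-2H-chromen-2-yl]phenyl acetate, cis-fused, configuration at C4a, C5, C8 and C8a not assigned (not isolated) | CC(C)=CCC/C(C)=C/CC1C(O[Si](C)(C)C)=CC(OC)(O[Si](C)(C)C)C2([N+](=O)[O-])C(=O)C[C@@H](c3ccc(OC(C)=O)cc3)OC12 | intermediate
14 | 4-[(2S)-8-geranyl-4-oxo-5,7-bis(trimethylsilyloxy)-3,4-dihydro-2H-chromen-2-yl]phenyl acetate (not isolated) | CC(C)=CCC/C(C)=C/Cc1c(O[Si](C)(C)C)cc(O[Si](C)(C)C)c2c1O[C@H](c1ccc(OC(C)=O)cc1)CC2=O | intermediate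
15 | 4-[(2S)-8-geranyl-5,7-dihydroxy-4-oxo-3,4-dihydro-2H-chromen-2-yl]phenyl acetate | CC(C)=CCC/C(C)=C/Cc1c(O)cc(O)c2c1O[C@H](c1ccc(OC(C)=O)cc1)CC2=O | intermediate
16 | sophoraflavanone A, (2S)-8-[(2E)-3,7-dimethylocta-2,6-dien-1-yl]-5,7-dihydroxy-2-(4-hydroxyphenyl)-2,3-dihydro-4H-chromen-4-one | CC(C)=CCC/C(C)=C/Cc1c(O)cc(O)c2c1O[C@H](c1ccc(O)cc1)CC2=O | target

## Step count and least certain steps

Total: 7 steps. Longest linear sequence: 5 steps (steps 3, 4, 5, 6, 7 from 6 and 7); the other branch is steps 1, 2, 6, 7.

**Step 6 (key step, proposed new method).** Most likely to go wrong: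
- Conjugate addition of the diene terminus without ring closure, followed by expulsion of O1 from C8a (addition–elimination at the push–pull alkene), which opens ring C.
- Cycloaddition through a nitro or carbonyl oxygen in place of the carbocyclic [4+2].
- Incomplete loss of HNO2, or nitrosation of the new electron-rich arene by the nitrite released.

Fallback with known chemistry (ring A first, ring C by catalytic asymmetric arylation): it sets out from 7 and rejoins the route at 16. C-Alkylation of commercial 2,4,6-trihydroxyacetophenone with 7 (K2CO3, acetone) should give 1-[3-geranyl-2,4,6-trihydroxyphenyl]ethan-1-one F1 after removal of O-alkylated and dialkylated material. MeOCH2Cl and iPr2NEt should cap the two less hindered hydroxyls and leave the chelated hydroxyl between geranyl and acetyl free, giving 1-[3-geranyl-2-hydroxy-4,6-bis(methoxymethoxy)phenyl]ethan-1-one F2; this fixes the future O1 next to the geranyl carbon, and the regiochemistry would have to be confirmed. Condensation with Me2NCH(OMe)2 (toluene, 90 °C) gives (2E)-3-(dimethylamino)-1-[3-geranyl-2-hydroxy-4,6-bis(methoxymethoxy)phenyl]prop-2-en-1-one F3, which on mild acid treatment (AcOH, CH2Cl2) closes with loss of dimethylamine to 8-geranyl-5,7-bis(methoxymethoxy)-4H-chromen-4-one F4. Enantioselective 1,4-addition of [4-(methoxymethoxy)phenyl]boronic acid then gives (2S)-8-geranyl-5,7-bis(methoxymethoxy)-2-[4-(methoxymethoxy)phenyl]chroman-4-one F5. The conditions are Pd(OCOCF3)2, the antipode of 4-tert-butyl-2-(pyridin-2-yl)-4,5-dihydrooxazole that delivers the 2S adduct, NH4PF6, H2O, ClCH2CH2Cl, 60 °C, and they are base-free. HCl in MeOH removes the three acetals to give 16. This is longer and ends with an acidic step, but each reaction type is established on its substrate class.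

**Step 2.** Most likely to go wrong:
- Competing nitration of ring B.
- Addition of water or trifluoroacetate to the very electrophilic product on work-up, with opening of ring C.
- Acid-promoted ionisation at C2.

Fallback (sulfinyl in place of nitro activation): it sets out from 4 and rejoins the route at 15. Electrophilic sulfenylation of 4 at C5 with PhSCl (CH2Cl2, −78 °C) should give 4-[(2S)-4-oxo-5-(phenylsulfanyl)-3,4-dihydro-2H-pyran-2-yl]phenyl acetate F6. One equivalent of mCPBA at −78 °C gives 4-[(2S)-4-oxo-5-(phenylsulfinyl)-3,4-dihydro-2H-pyran-2-yl]phenyl acetate F7 as a mixture of sulfur epimers. F7 and 12 in toluene (rt, then 80–110 °C) should undergo the same cycloaddition, followed by syn-elimination of benzenesulfenic acid and loss of methanol; citric acid work-up then gives 15.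

**Step 1.** Most likely to go wrong:
- Insufficient or reversed facial selectivity for this acyloxy-substituted aldehyde.
- Exchange of the aryl ester with titanium-bound isopropoxide.

Fallback (metal-free hydrogen-bond catalysis with an amino diene): it sets out from 1 and rejoins the route at 4. Compound 1 and commercial (E)-3-(tert-butyldimethylsilyloxy)-N,N-dimethylbuta-1,3-dien-1-amine are combined in toluene at −40 °C with the antipode of 2,2-dimethyl-α,α,α',α'-tetra(1-naphthyl)-1,3-dioxolane-4,5-dimethanol that shields the Re face. This should give 4-[(2S)-6-(dimethylamino)-4-(tert-butyldimethylsilyloxy)-3,6-dihydro-2H-pyran-2-yl]phenyl acetate F8. Acetyl chloride (CH2Cl2, −78 °C) then removes the amino and silyl groups to give 4.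

**Step 5.** Most likely to go wrong:
- Hydrolysis of the ketene acetal during isolation.
- Partial C-silylation.
- Formation of the C3=C4 isomer whose chain points inward and blocks the s-cis conformation.

Fallback (a more robust, ring-tied diene): it sets out from 7 and rejoins the route at 15. The lithium dienolate of commercial 2,2,6-trimethyl-4H-1,3-dioxin-4-one (LiN(iPr)2, THF–DMPU, −78 °C) is alkylated at the γ-carbon with 7 to give 6-[(3E)-4,8-dimethylnona-3,7-dien-1-yl]-2,2-dimethyl-4H-1,3-dioxin-4-one F9. LiN(iPr)2 and Me3SiCl then give trimethyl({6-[(3E)-4,8-dimethylnona-3,7-dien-1-ylidene]-2,2-dimethyl-6H-1,3-dioxin-4-yl}oxy)silane F10. Under the conditions of step 6, F10 and 5 should add with the same orientation (alkylidene carbon to C8a, silyloxy-bearing carbon to C4a). Aromatisation with loss of HNO2 and of acetone from the ketal bridge, then desilylation, gives 15.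

## Further compounds

F1 | step 6 | 1-{3-[(2E)-3,7-dimethylocta-2,6-dien-1-yl]-2,4,6-trihydroxyphenyl}ethan-1-one | CC(C)=CCC/C(C)=C/Cc1c(O)cc(O)c(C(C)=O)c1O
F2 | step 6 | 1-{3-[(2E)-3,7-dimethylocta-2,6-dien-1-yl]-2-hydroxy-4,6-bis(methoxymethoxy)phenyl}ethan-1-one | CC(C)=CCC/C(C)=C/Cc1c(OCOC)cc(OCOC)c(C(C)=O)c1O
F3 | step 6 | (2E)-3-(dimethylamino)-1-{3-[(2E)-3,7-dimethylocta-2,6-dien-1-yl]-2-hydroxy-4,6-bis(methoxymethoxy)phenyl}prop-2-en-1-one | CC(C)=CCC/C(C)=C/Cc1c(OCOC)cc(OCOC)c(C(=O)/C=C/N(C)C)c1O
F4 | step 6 | 8-[(2E)-3,7-dimethylocta-2,6-dien-1-yl]-5,7-bis(methoxymethoxy)-4H-chromen-4-one | CC(C)=CCC/C(C)=C/Cc1c(OCOC)cc(OCOC)c2c1OC=CC2=O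
F5 | step 6 | (2S)-8-[(2E)-3,7-dimethylocta-2,6-dien-1-yl]-5,7-bis(methoxymethoxy)-2-[4-(methoxymethoxy)phenyl]chroman-4-one | CC(C)=CCC/C(C)=C/Cc1c(OCOC)cc(OCOC)c2c1O[C@H](c1ccc(OCOC)cc1)CC2=O
F6 | step 2 | 4-[(2S)-4-oxo-5-(phenylsulfanyl)-3,4-dihydro-2H-pyran-2-yl]phenyl acetate | O=C1C[C@@H](c2ccc(OC(C)=O)cc2)OC=C1Sc1ccccc1
F7 | step 2 | 4-[(2S)-4-oxo-5-(phenylsulfinyl)-3,4-dihydro-2H-pyran-2-yl]phenyl acetate (sulfur epimers) | O=C1C[C@@H](c2ccc(OC(C)=O)cc2)OC=C1S(=O)c1ccccc1
F8 | step 1 | 4-[(2S)-6-(dimethylamino)-4-(tert-butyldimethylsilyloxy)-3,6-dihydro-2H-pyran-2-yl]phenyl acetate (C6 configuration undefined) | CN(C)C1C=C(O[Si](C)(C)C(C)(C)C)C[C@@H](c2ccc(OC(C)=O)cc2)O1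
F9 | step 5 | 6-[(3E)-4,8-dimethylnona-3,7-dien-1-yl]-2,2-dimethyl-4H-1,3-dioxin-4-one | CC(C)=CCC/C(C)=C/CCC1=CC(=O)OC(C)(C)O1
F10 | step 5 | trimethyl({6-[(3E)-4,8-dimethylnona-3,7-dien-1-ylidene]-2,2-dimethyl-6H-1,3-dioxin-4-yl}oxy)silane (exocyclic alkene geometry undefined) | CC(C)=CCC/C(C)=C/CC=C1C=C(O[Si](C)(C)C)OC(C)(C)O1
A1 | alternative 1 | (3R)-3-(tert-butyldimethylsilyloxy)-1-[3-geranyl-2-hydroxy-4,6-bis(methoxymethoxy)phenyl]-3-[4-(methoxymethoxy)phenyl]propan-1-one | CC(C)=CCC/C(C)=C/Cc1c(OCOC)cc(OCOC)c(C(=O)C[C@@H](O[Si](C)(C)C(C)(C)C)c2ccc(OCOC)cc2)c1O
A2 | alternative 1 | (3R)-3-(tert-butyldimethylsilyloxy)-3-[4-(methoxymethoxy)phenyl]propanoic acid | OC(=O)C[C@@H](O[Si](C)(C)C(C)(C)C)c1ccc(OCOC)cc1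
A3 | alternative 1 | 2-[(2E)-3,7-dimethylocta-2,6-dien-1-yl]-3,5-bis(methoxymethoxy)-6-(trimethylsilyl)phenyl trifluoromethanesulfonate | CC(C)=CCC/C(C)=C/Cc1c(OCOC)cc(OCOC)c([Si](C)(C)C)c1OS(=O)(=O)C(F)(F)F
A4 | alternative 2 | 8-geranyl-5,7-bis(methoxymethoxy)-2-[4-(methoxymethoxy)phenyl]chromen-4-one | CC(C)=CCC/C(C)=C/Cc1c(OCOC)cc(OCOC)c2c1OC(c1ccc(OCOC)cc1)=CC2=O
A5 | alternative 2 | 2-[(2E)-3,7-dimethylocta-2,6-dien-1-yl]-6-iodo-3,5-bis(methoxymethoxy)phenol | CC(C)=CCC/C(C)=C/Cc1c(OCOC)cc(OCOC)c(I)c1O
A6 | alternative 2 | 1-ethynyl-4-(methoxymethoxy)benzene | COCOc1ccc(C#C)cc1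
A7 | alternative 2 | carbon monoxide | [C-]#[O+]
A8 | alternative 3 | (2S)-5,7-bis(tert-butyldimethylsilyloxy)-2-[4-(tert-butyldimethylsilyloxy)phenyl]-8-geranylchroman-4-one | CC(C)=CCC/C(C)=C/Cc1c(O[Si](C)(C)C(C)(C)C)cc(O[Si](C)(C)C(C)(C)C)c2c1O[C@H](c1ccc(O[Si](C)(C)C(C)(C)C)cc1)CC2=O
A9 | alternative 3 | 2-diazo-1-[4,6-bis(tert-butyldimethylsilyloxy)-2-{[4-(tert-butyldimethylsilyloxy)phenyl]methoxy}-3-geranylphenyl]ethan-1-one | CC(C)=CCC/C(C)=C/Cc1c(O[Si](C)(C)C(C)(C)C)cc(O[Si](C)(C)C(C)(C)C)c(C(=O)C=[N+]=[N-])c1OCc1ccc(O[Si](C)(C)C(C)(C)C)cc1
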